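Everything rests on cutting the C2–C3 bond of ring A. This exposes the C3 allylic carbinol, flanked by the C1=C2 alkene and the methyl-bearing C4, as the product of an alkenyl-metal addition to an aldehyde. A chromium/nickel-mediated closure of a fully functionalised ring B building block forms this bond, ring A and the C3 stereocentre in one operation. Its substrate is a cyclohexenone (ring B) that already carries the C5 quaternary centre, the C7 ketol with its acetoxypropenyl arm, a methyl-branched C4 aldehyde side chain and a (Z)-2-iodovinyl group on C10. C5 comes from an Ireland–Claisen chirality transfer, C4 from an Evans methylation.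

Key step: step 19

Remark: atoms are labelled as in an eremophilane (ring A = C1–C5 and C10, ring B = C5–C10, C11–C13 = the propenyl unit on C7, C14 = methyl on C5, C15 = methyl on C4); the ring-closure substrate 26 keeps the free C7 hydroxyl and the C13 acetate, and its C3 aldehyde is unmasked only one step before the closure and used without purification.

Step 1
Reactants: 1 3-methylcyclohex-2-en-1-one
Product: 2 2-iodo-3-methylcyclohex-2-en-1-one
Conditions: I2, K2CO3, 4-(dimethylamino)pyridine (20 mol%), THF–H2O, rt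
Reagents that add atoms: iodine, SMILES II
Why: Nucleophile-catalysed α-iodination of an enone (conjugate addition of the pyridine catalyst, iodination of the enolate at C2 and elimination, as in a Baylis–Hillman manifold), which touches only the α-vinylic position.

Step 2
Reactants: 2 2-iodo-3-methylcyclohex-2-en-1-one
Product: 3 (1S)-2-iodo-3-methylcyclohex-2-en-1-ol
Conditions: BH3·SMe2, (R)-1-methyl-3,3-diphenyltetrahydro-1H,3H-pyrrolo[1,2-c][1,3,2]oxazaborole (20 mol%), THF, 0 °C; MeOH quench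
Reagents that add atoms: none
Why: Corey–Bakshi–Shibata reduction, in which the 2-iodoalkenyl arm acts as the large carbonyl substituent so that the (R)-oxazaborolidine–borane complex delivers hydride to one face and should give the (S)-carbinol that later encodes C5.

Step 3
Reactants: 3 (1S)-2-iodo-3-methylcyclohex-2-en-1-ol; 4 ethynyltrimethylsilane
Product: 5 (1S)-3-methyl-2-[(trimethylsilyl)ethynyl]cyclohex-2-en-1-ol
Conditions: Pd(PPh3)2Cl2 (3 mol%), CuI (6 mol%), i-Pr2NH, THF, rt
Reagents that add atoms: none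
Why: Sonogashira coupling of an alkenyl iodide with a terminal alkyne, which tolerates the free allylic alcohol and brings in the two carbons that become C1 and C2.

Step 4
Reactants: 5 (1S)-3-methyl-2-[(trimethylsilyl)ethynyl]cyclohex-2-en-1-ol
Product: 6 (1S)-3-methyl-2-[(trimethylsilyl)ethynyl]cyclohex-2-en-1-yl acetate
Conditions: Ac2O, pyridine, 4-(dimethylamino)pyridine (5 mol%), CH2Cl2, 0 °C to rt
Reagents that add atoms: acetic anhydride, SMILES CC(=O)OC(C)=O
Why: Nucleophile-catalysed acetylation of a secondary alcohol, which does not touch the carbinol configuration.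

Step 5
Reactants: 6 (1S)-3-methyl-2-[(trimethylsilyl)ethynyl]cyclohex-2-en-1-yl acetate
Product: 9 2-[(1S)-1-methyl-2-[(trimethylsilyl)ethynyl]cyclohex-2-en-1-yl]acetic acid, via silyl ketene acetal 7 (not isolated), via trimethylsilyl ester 8 (not isolated)
Conditions: LiN(i-Pr)2, THF, −78 °C; Me3SiCl–Et3N, −78 °C to rt, then 60 °C; 1 M HCl work-up
Reagents that add atoms: none
Why: Ireland–Claisen rearrangement, in which the O-silylated acetate enolate undergoes a suprafacial [3,3] shift across the ring face that carried the oxygen, so that the carbinol configuration of 6 is relayed completely into the quaternary centre C5 (S) while the ring alkene moves to C9=C10.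

Step 6
Reactants: 9 2-[(1S)-1-methyl-2-[(trimethylsilyl)ethynyl]cyclohex-2-en-1-yl]acetic acid; 10 (4S)-4-benzyl-1,3-oxazolidin-2-one
Product: 12 (4S)-4-benzyl-3-{2-[(1S)-1-methyl-2-[(trimethylsilyl)ethynyl]cyclohex-2-en-1-yl]acetyl}-1,3-oxazolidin-2-one, via mixed pivalic anhydride 11 (not isolated)
Conditions: t-BuCOCl, Et3N, THF, −20 °C; then 10, LiCl, rt
Reagents that add atoms: none
Why: N-Acylation of an oxazolidinone through a pivalic mixed anhydride (Evans auxiliary attachment), in which the lithium chloride–amine activated oxazolidinone attacks the less hindered acyl carbonyl.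

Step 7
Reactants: 12 (4S)-4-benzyl-3-{2-[(1S)-1-methyl-2-[(trimethylsilyl)ethynyl]cyclohex-2-en-1-yl]acetyl}-1,3-oxazolidin-2-one
Product: 13 (4S)-4-benzyl-3-{(2S)-2-[(1S)-1-methyl-2-[(trimethylsilyl)ethynyl]cyclohex-2-en-1-yl]propanoyl}-1,3-oxazolidin-2-one
Conditions: NaN(SiMe3)2, THF, −78 °C; MeI, −78 to −40 °C
Reagents that add atoms: iodomethane, SMILES CI
Why: Evans asymmetric alkylation, in which the chelated sodium (Z)-enolate is methylated on the face remote from the benzyl group of the auxiliary, which should set C4 as (S) under reagent control next to the quaternary C5.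

Step 8
Reactants: 13 (4S)-4-benzyl-3-{(2S)-2-[(1S)-1-methyl-2-[(trimethylsilyl)ethynyl]cyclohex-2-en-1-yl]propanoyl}-1,3-oxazolidin-2-one
Product: 14 (2S)-2-[(1S)-1-methyl-2-[(trimethylsilyl)ethynyl]cyclohex-2-en-1-yl]propan-1-ol
Conditions: LiBH4, H2O (1 equiv), Et2O, 0 °C
Reagents that add atoms: none
Why: Reductive cleavage of an N-acyloxazolidinone by borohydride at the exocyclic carbonyl, which gives the primary alcohol without enolisation of C4 and returns the auxiliary.

Step 9
Reactants: 14 (2S)-2-[(1S)-1-methyl-2-[(trimethylsilyl)ethynyl]cyclohex-2-en-1-yl]propan-1-ol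
Product: 15 tert-butyl{(2S)-2-[(1S)-1-methyl-2-[(trimethylsilyl)ethynyl]cyclohex-2-en-1-yl]propoxy}diphenylsilane
Conditions: t-BuPh2SiCl, imidazole, DMF, rt
Reagents that add atoms: tert-butyl(chloro)diphenylsilane, SMILES CC(C)(C)[Si](Cl)(c1ccccc1)c1ccccc1
Why: Silyl ether formation at an unhindered primary alcohol, the tert-butyldiphenylsilyl group being chosen because it survives the chromium oxidation, the strong bases and the mild acid that follow.

Step 10
Reactants: 15 tert-butyl{(2S)-2-[(1S)-1-methyl-2-[(trimethylsilyl)ethynyl]cyclohex-2-en-1-yl]propoxy}diphenylsilane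
Product: 16 (4S)-4-[(2S)-1-(tert-butyldiphenylsilyloxy)propan-2-yl]-4-methyl-3-[(trimethylsilyl)ethynyl]cyclohex-2-en-1-one
Conditions: CrO3, 3,5-dimethylpyrazole, CH2Cl2, −20 °C
Reagents that add atoms: chromium trioxide, SMILES O=[Cr](=O)=O
Why: Allylic oxidation of a cyclohexene to the enone with the CrO3–3,5-dimethylpyrazole complex, which can only end at C8 because C8 is the sole allylic methylene (C5 is quaternary) and any transposed tertiary chromate would relay back to the same enone.

Step 11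
Reactants: 17 2-bromoprop-2-en-1-ol
Product: 18 [(2-bromoprop-2-en-1-yl)oxy]triethylsilane
Conditions: Et3SiCl, imidazole, CH2Cl2, 0 °C
Reagents that add atoms: chlorotriethylsilane, SMILES CC[Si](Cl)(CC)CC
Why: Silyl ether formation at a primary allylic alcohol, which masks the hydroxyl for the palladium-mediated coupling and can be removed later without loss of the other silyl groups.

Step 12
Reactants: 16 (4S)-4-[(2S)-1-(tert-butyldiphenylsilyloxy)propan-2-yl]-4-methyl-3-[(trimethylsilyl)ethynyl]cyclohex-2-en-1-one; 18 [(2-bromoprop-2-en-1-yl)oxy]triethylsilane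
Product: 19 (4S,6RS)-4-[(2S)-1-(tert-butyldiphenylsilyloxy)propan-2-yl]-4-methyl-6-[3-(triethylsilyloxy)prop-1-en-2-yl]-3-[(trimethylsilyl)ethynyl]cyclohex-2-en-1-one
Conditions: LiN(SiMe3)2 (2.2 equiv), THF, −78 to 0 °C; then 18, Pd2(dba)3 (2.5 mol%), P(t-Bu)3·HBF4 (10 mol%), toluene, rt
Reagents that add atoms: none
Why: Palladium-catalysed α-alkenylation of a ketone enolate (enolate cross-coupling of the α-arylation family), in which C7 is the only enolisable carbon of 16 and its lithium enolate couples with the alkenylpalladium bromide formed from 18 to give the C7–C11 bond, the configuration at C7 being irrelevant because the next step erases it.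

Step 13
Reactants: 19 (4S,6RS)-4-[(2S)-1-(tert-butyldiphenylsilyloxy)propan-2-yl]-4-methyl-6-[3-(triethylsilyloxy)prop-1-en-2-yl]-3-[(trimethylsilyl)ethynyl]cyclohex-2-en-1-one
Product: 21 (4S,6S)-4-[(2S)-1-(tert-butyldiphenylsilyloxy)propan-2-yl]-6-hydroxy-6-(3-hydroxyprop-1-en-2-yl)-4-methyl-3-[(trimethylsilyl)ethynyl]cyclohex-2-en-1-one, via triethylsilyl ether ketol 20 (not isolated)
Conditions: KN(SiMe3)2, THF, −78 °C; 2-(phenylsulfonyl)-3-phenyloxaziridine, −78 °C; AcOH then aqueous NH4Cl at −78 °C; then pyridinium p-toluenesulfonate (10 mol%), MeOH, 0 °C to rt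
Reagents that add atoms: 2-(phenylsulfonyl)-3-phenyloxaziridine, SMILES O=S(=O)(N1OC1c1ccccc1)c1ccccc1
Why: Davis oxaziridine hydroxylation of a potassium dienolate at its α-carbon followed by acid-catalysed methanolysis of the primary triethylsilyl ether, in which the oxidant should approach C7 anti to the C4-bearing side chain of C5 (held pseudoaxial by A(1,2) strain against the alkynyl group on C10) and so place the hydroxyl cis to the C5 methyl (7S).

Step 14
Reactants: 21 (4S,6S)-4-[(2S)-1-(tert-butyldiphenylsilyloxy)propan-2-yl]-6-hydroxy-6-(3-hydroxyprop-1-en-2-yl)-4-methyl-3-[(trimethylsilyl)ethynyl]cyclohex-2-en-1-one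
Product: 22 (4S,6S)-6-[3-(acetyloxy)prop-1-en-2-yl]-4-[(2S)-1-(tert-butyldiphenylsilyloxy)propan-2-yl]-6-hydroxy-4-methyl-3-[(trimethylsilyl)ethynyl]cyclohex-2-en-1-one
Conditions: Ac2O, pyridine, CH2Cl2, 0 °C
Reagents that add atoms: acetic anhydride, SMILES CC(=O)OC(C)=O
Why: Selective acetylation, in which the primary allylic hydroxyl reacts while the hindered tertiary hydroxyl of the ketol does not.

Step 15
Reactants: 22 (4S,6S)-6-[3-(acetyloxy)prop-1-en-2-yl]-4-[(2S)-1-(tert-butyldiphenylsilyloxy)propan-2-yl]-6-hydroxy-4-methyl-3-[(trimethylsilyl)ethynyl]cyclohex-2-en-1-one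
Product: 23 (4S,6S)-6-[3-(acetyloxy)prop-1-en-2-yl]-4-[(2S)-1-(tert-butyldiphenylsilyloxy)propan-2-yl]-6-hydroxy-3-(iodoethynyl)-4-methylcyclohex-2-en-1-one
Conditions: N-iodosuccinimide, AgNO3 (10 mol%), acetone, rt, dark
Reagents that add atoms: N-iodosuccinimide, SMILES O=C1CCC(=O)N1I
Why: Silver-catalysed iododesilylation of a trimethylsilyl alkyne with N-iodosuccinimide, which runs through the silver acetylide under neutral conditions that leave the acetate, the ketol and the silyl ether untouched.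

Step 16
Reactants: 23 (4S,6S)-6-[3-(acetyloxy)prop-1-en-2-yl]-4-[(2S)-1-(tert-butyldiphenylsilyloxy)propan-2-yl]-6-hydroxy-3-(iodoethynyl)-4-methylcyclohex-2-en-1-one
Product: 24 (4S,6S)-6-[3-(acetyloxy)prop-1-en-2-yl]-4-[(2S)-1-(tert-butyldiphenylsilyloxy)propan-2-yl]-6-hydroxy-3-[(Z)-2-iodoethenyl]-4-methylcyclohex-2-en-1-one
Conditions: 2-nitrobenzenesulfonyl hydrazide, Et3N, THF–i-PrOH, rt, dark
Reagents that add atoms: none
Why: Diimide reduction of a 1-iodoalkyne, in which concerted syn delivery of two hydrogens can give only the (Z)-iodoalkene and the iodoalkyne reacts faster than the trisubstituted enone alkene or the hindered 1,1-disubstituted alkene.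

Step 17
Reactants: 24 (4S,6S)-6-[3-(acetyloxy)prop-1-en-2-yl]-4-[(2S)-1-(tert-butyldiphenylsilyloxy)propan-2-yl]-6-hydroxy-3-[(Z)-2-iodoethenyl]-4-methylcyclohex-2-en-1-one
Product: 25 (4S,6S)-6-[3-(acetyloxy)prop-1-en-2-yl]-6-hydroxy-4-[(2S)-1-hydroxypropan-2-yl]-3-[(Z)-2-iodoethenyl]-4-methylcyclohex-2-en-1-one
Conditions: HF·pyridine, pyridine, THF, 0 °C to rt
Reagents that add atoms: none
Why: Fluoride-mediated desilylation under buffered conditions, which frees the primary C3 hydroxyl without affecting the acetate, the tertiary alcohol or the alkenyl iodide.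

Step 18
Reactants: 25 (4S,6S)-6-[3-(acetyloxy)prop-1-en-2-yl]-6-hydroxy-4-[(2S)-1-hydroxypropan-2-yl]-3-[(Z)-2-iodoethenyl]-4-methylcyclohex-2-en-1-one
Product: 26 (2S)-2-[(1S,5S)-5-[3-(acetyloxy)prop-1-en-2-yl]-5-hydroxy-2-[(Z)-2-iodoethenyl]-1-methyl-4-oxocyclohex-2-en-1-yl]propanal
Conditions: Dess–Martin periodinane, NaHCO3, CH2Cl2, 0 °C to rt; used crude
Reagents that add atoms: none
Why: Dess–Martin oxidation of a primary alcohol under bicarbonate buffering, which gives the aldehyde without base so that the epimerisable C4 centre is kept, the tertiary alcohol being inert.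

Step 19
Reactants: 26 (2S)-2-[(1S,5S)-5-[3-(acetyloxy)prop-1-en-2-yl]-5-hydroxy-2-[(Z)-2-iodoethenyl]-1-methyl-4-oxocyclohex-2-en-1-yl]propanal
Product: 27 (3S,4S,5S,7S)-13-acetoxy-3,7-dihydroxyeremophila-1,9,11(12)-trien-8-one
Conditions: CrCl2 (8 equiv), NiCl2 (1 mol% of the CrCl2), degassed DMF, rt, 5 mM, slow addition of 26
Reagents that add atoms: none
Why: Zerovalent nickel, generated from NiCl2 by CrCl2, inserts into the C2–I bond, and transmetalation to trivalent chromium gives a (Z)-alkenylchromium species that adds to the C3 aldehyde. The closest known reaction type is the intramolecular Nozaki–Hiyama–Kishi alkenyl iodide–aldehyde coupling. Ring A is closed by a 6-exo-trig attack of C2 on the C3 carbonyl, which only the (Z)-alkene geometry permits. The new C3 centre is controlled by C4 and C5: in the half-chair transition state the C5 methyl is axial and the C4 methyl equatorial, so the chromium-bound oxygen should take the pseudo-equatorial position and give the (3S)-alcohol, trans to the C4 methyl. The step needs chemoselectivity for the aldehyde over the C8 enone and tolerance of the free C7 hydroxyl and the allylic acetate; the low basicity and strong aldehyde preference of alkenylchromium reagents, the fast insertion of nickel into the electron-poor alkenyl iodide and the low NiCl2 loading secure this.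

Step 20
Reactants: 28 (R)-2-methylbutanoic acid
Product: 29 (2R)-2-methylbutan-1-ol
Conditions: LiAlH4, Et2O, 0 °C to rt
Reagents that add atoms: none
Why: Hydride reduction of a carboxylic acid (via its carboxylate) to the primary alcohol, which cannot racemise the α-stereocentre.

Step 21
Reactants: 29 (2R)-2-methylbutan-1-ol
Product: 31 (2E,4R)-2,4-dimethylhex-2-enal, via (R)-2-methylbutanal 30 (not isolated)
Conditions: PhI(OAc)2, 2,2,6,6-tetramethylpiperidin-1-oxyl (10 mol%), CH2Cl2, rt; then Ph3P=C(CH3)CHO, toluene, 80 °C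
Reagents that add atoms: 2-(triphenylphosphoranylidene)propanal, SMILES CC(C=O)=P(c1ccccc1)(c1ccccc1)c1ccccc1
Why: Oxoammonium-catalysed oxidation to the aldehyde followed in the same flask by a Wittig reaction with a stabilised formyl ylide, which is (E)-selective and avoids isolation of the volatile and racemisation-prone aldehyde.

Step 22
Reactants: 31 (2E,4R)-2,4-dimethylhex-2-enal
Product: 32 ethyl (2E,4E,6R)-4,6-dimethylocta-2,4-dienoate
Conditions: (EtO)2P(O)CH2CO2Et, NaH, THF, 0 °C to rt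
Reagents that add atoms: triethyl phosphonoacetate, SMILES CCOC(=O)CP(=O)(OCC)OCC
Why: Horner–Wadsworth–Emmons olefination of an enal with a stabilised phosphonate anion, which gives the (2E)-dienoate.

Step 23
Reactants: 32 ethyl (2E,4E,6R)-4,6-dimethylocta-2,4-dienoate
Product: 33 (2E,4E,6R)-4,6-dimethylocta-2,4-dienoic acid
Conditions: LiOH, THF–MeOH–H2O, rt; then 1 M HCl
Reagents that add atoms: lithium hydroxide, SMILES [Li+].[OH-]
Why: Saponification of an ethyl ester, which is safe because the acid has no stereocentre α to the carboxyl group.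

Step 24
Reactants: 27 (3S,4S,5S,7S)-13-acetoxy-3,7-dihydroxyeremophila-1,9,11(12)-trien-8-one; 33 (2E,4E,6R)-4,6-dimethylocta-2,4-dienoic acid
Product: 35 (3S,4S,5S,7S)-13-acetoxy-7-hydroxy-8-oxoeremophila-1,9,11(12)-trien-3-yl (2E,4E,6R)-4,6-dimethylocta-2,4-dienoate (target), via mixed trichlorobenzoic anhydride 34 (not isolated)
Conditions: 2,4,6-trichlorobenzoyl chloride, Et3N, THF, rt; then 27, 4-(dimethylamino)pyridine, toluene, rt
Reagents that add atoms: none
Why: Yamaguchi esterification, in which the mixed anhydride acylates the secondary C3 hydroxyl under nucleophilic catalysis with retention at C3 while the tertiary C7 hydroxyl is too hindered to react.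

Compound list
1 | 3-methylcyclohex-2-en-1-one | CC1=CC(=O)CCC1 | starting material
2 | 2-iodo-3-methylcyclohex-2-en-1-one | CC1=C(I)C(=O)CCC1 | intermediate
3 | (1S)-2-iodo-3-methylcyclohex-2-en-1-ol | O[C@H]1CCCC(C)=C1I | intermediate
4 | ethynyltrimethylsilane | C#C[Si](C)(C)C | starting material
5 | (1S)-3-methyl-2-[(trimethylsilyl)ethynyl]cyclohex-2-en-1-ol | O[C@H]1CCCC(C)=C1C#C[Si](C)(C)C | intermediate
6 | (1S)-3-methyl-2-[(trimethylsilyl)ethynyl]cyclohex-2-en-1-yl acetate | CC(=O)O[C@H]1CCCC(C)=C1C#C[Si](C)(C)C | intermediate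
7 | trimethylsilyl ketene acetal of 6, (1S)-3-methyl-2-[(trimethylsilyl)ethynyl]cyclohex-2-en-1-yl 1-(trimethylsilyloxy)ethenyl ether | C=C(O[Si](C)(C)C)O[C@H]1CCCC(C)=C1C#C[Si](C)(C)C | intermediate
8 | trimethylsilyl 2-[(1S)-1-methyl-2-[(trimethylsilyl)ethynyl]cyclohex-2-en-1-yl]acetate | C[Si](C)(C)OC(=O)C[C@]1(C)CCCC=C1C#C[Si](C)(C)C | intermediate
9 | 2-[(1S)-1-methyl-2-[(trimethylsilyl)ethynyl]cyclohex-2-en-1-yl]acetic acid | OC(=O)C[C@]1(C)CCCC=C1C#C[Si](C)(C)C | intermediate
10 | (4S)-4-benzyl-1,3-oxazolidin-2-one | O=C1OC[C@H](Cc2ccccc2)N1 | starting material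
11 | mixed anhydride of 9 with pivalic acid | CC(C)(C)C(=O)OC(=O)C[C@]1(C)CCCC=C1C#C[Si](C)(C)C | intermediate
12 | (4S)-4-benzyl-3-{2-[(1S)-1-methyl-2-[(trimethylsilyl)ethynyl]cyclohex-2-en-1-yl]acetyl}-1,3-oxazolidin-2-one | O=C1OC[C@H](Cc2ccccc2)N1C(=O)C[C@]1(C)CCCC=C1C#C[Si](C)(C)C | intermediate
13 | (4S)-4-benzyl-3-{(2S)-2-[(1S)-1-methyl-2-[(trimethylsilyl)ethynyl]cyclohex-2-en-1-yl]propanoyl}-1,3-oxazolidin-2-one | O=C1OC[C@H](Cc2ccccc2)N1C(=O)[C@@H](C)[C@]1(C)CCCC=C1C#C[Si](C)(C)C | intermediate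
14 | (2S)-2-[(1S)-1-methyl-2-[(trimethylsilyl)ethynyl]cyclohex-2-en-1-yl]propan-1-ol | OC[C@@H](C)[C@]1(C)CCCC=C1C#C[Si](C)(C)C | intermediate
15 | tert-butyl{(2S)-2-[(1S)-1-methyl-2-[(trimethylsilyl)ethynyl]cyclohex-2-en-1-yl]propoxy}diphenylsilane | CC(C)(C)[Si](OC[C@@H](C)[C@]1(C)CCCC=C1C#C[Si](C)(C)C)(c1ccccc1)c1ccccc1 | intermediate
16 | (4S)-4-[(2S)-1-(tert-butyldiphenylsilyloxy)propan-2-yl]-4-methyl-3-[(trimethylsilyl)ethynyl]cyclohex-2-en-1-one | CC(C)(C)[Si](OC[C@@H](C)[C@]1(C)CCC(=O)C=C1C#C[Si](C)(C)C)(c1ccccc1)c1ccccc1 | intermediate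
17 | 2-bromoprop-2-en-1-ol | OCC(Br)=C | starting material
18 | [(2-bromoprop-2-en-1-yl)oxy]triethylsilane | C=C(Br)CO[Si](CC)(CC)CC | intermediate
19 | (4S,6RS)-4-[(2S)-1-(tert-butyldiphenylsilyloxy)propan-2-yl]-4-methyl-6-[3-(triethylsilyloxy)prop-1-en-2-yl]-3-[(trimethylsilyl)ethynyl]cyclohex-2-en-1-one | CC(C)(C)[Si](OC[C@@H](C)[C@]1(C)CC(C(=C)CO[Si](CC)(CC)CC)C(=O)C=C1C#C[Si](C)(C)C)(c1ccccc1)c1ccccc1 | intermediate
20 | (4S,6S)-4-[(2S)-1-(tert-butyldiphenylsilyloxy)propan-2-yl]-6-hydroxy-4-methyl-6-[3-(triethylsilyloxy)prop-1-en-2-yl]-3-[(trimethylsilyl)ethynyl]cyclohex-2-en-1-one | CC(C)(C)[Si](OC[C@@H](C)[C@]1(C)C[C@](O)(C(=C)CO[Si](CC)(CC)CC)C(=O)C=C1C#C[Si](C)(C)C)(c1ccccc1)c1ccccc1 | intermediate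
21 | (4S,6S)-4-[(2S)-1-(tert-butyldiphenylsilyloxy)propan-2-yl]-6-hydroxy-6-(3-hydroxyprop-1-en-2-yl)-4-methyl-3-[(trimethylsilyl)ethynyl]cyclohex-2-en-1-one | CC(C)(C)[Si](OC[C@@H](C)[C@]1(C)C[C@](O)(C(=C)CO)C(=O)C=C1C#C[Si](C)(C)C)(c1ccccc1)c1ccccc1 | intermediate
22 | (4S,6S)-6-[3-(acetyloxy)prop-1-en-2-yl]-4-[(2S)-1-(tert-butyldiphenylsilyloxy)propan-2-yl]-6-hydroxy-4-methyl-3-[(trimethylsilyl)ethynyl]cyclohex-2-en-1-one | CC(C)(C)[Si](OC[C@@H](C)[C@]1(C)C[C@](O)(C(=C)COC(C)=O)C(=O)C=C1C#C[Si](C)(C)C)(c1ccccc1)c1ccccc1 | intermediate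
23 | (4S,6S)-6-[3-(acetyloxy)prop-1-en-2-yl]-4-[(2S)-1-(tert-butyldiphenylsilyloxy)propan-2-yl]-6-hydroxy-3-(iodoethynyl)-4-methylcyclohex-2-en-1-one | CC(C)(C)[Si](OC[C@@H](C)[C@]1(C)C[C@](O)(C(=C)COC(C)=O)C(=O)C=C1C#CI)(c1ccccc1)c1ccccc1 | intermediate
24 | (4S,6S)-6-[3-(acetyloxy)prop-1-en-2-yl]-4-[(2S)-1-(tert-butyldiphenylsilyloxy)propan-2-yl]-6-hydroxy-3-[(Z)-2-iodoethenyl]-4-methylcyclohex-2-en-1-one | CC(C)(C)[Si](OC[C@@H](C)[C@]1(C)C[C@](O)(C(=C)COC(C)=O)C(=O)C=C1/C=C\I)(c1ccccc1)c1ccccc1 | intermediate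
25 | (4S,6S)-6-[3-(acetyloxy)prop-1-en-2-yl]-6-hydroxy-4-[(2S)-1-hydroxypropan-2-yl]-3-[(Z)-2-iodoethenyl]-4-methylcyclohex-2-en-1-one | OC[C@@H](C)[C@]1(C)C[C@](O)(C(=C)COC(C)=O)C(=O)C=C1/C=C\I | intermediate
26 | (2S)-2-[(1S,5S)-5-[3-(acetyloxy)prop-1-en-2-yl]-5-hydroxy-2-[(Z)-2-iodoethenyl]-1-methyl-4-oxocyclohex-2-en-1-yl]propanal (ring B iodo-dienone aldehyde) | C=C(COC(C)=O)[C@@]1(O)C[C@@](C)([C@H](C)C=O)C(=CC1=O)/C=C\I | intermediate
27 | (3S,4S,5S,7S)-13-acetoxy-3,7-dihydroxyeremophila-1,9,11(12)-trien-8-one (C3 alcohol of the complete core) | C=C(COC(C)=O)[C@@]1(O)C[C@]2(C)C(=CC1=O)C=C[C@H](O)[C@H]2C | intermediate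
28 | (R)-2-methylbutanoic acid | OC(=O)[C@H](C)CC | starting material
29 | (2R)-2-methylbutan-1-ol | OC[C@H](C)CC | intermediate
30 | (R)-2-methylbutanal | O=C[C@H](C)CC | intermediate
31 | (2E,4R)-2,4-dimethylhex-2-enal | O=C/C(C)=C/[C@H](C)CC | intermediate
32 | ethyl (2E,4E,6R)-4,6-dimethylocta-2,4-dienoate | CCOC(=O)/C=C/C(C)=C/[C@H](C)CC | intermediate
33 | (2E,4E,6R)-4,6-dimethylocta-2,4-dienoic acid | OC(=O)/C=C/C(C)=C/[C@H](C)CC | intermediate
34 | mixed anhydride of 33 with 2,4,6-trichlorobenzoic acid | O=C(OC(=O)/C=C/C(C)=C/[C@H](C)CC)c1c(Cl)cc(Cl)cc1Cl | intermediate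
35 | (3S,4S,5S,7S)-13-acetoxy-7-hydroxy-8-oxoeremophila-1,9,11(12)-trien-3-yl (2E,4E,6R)-4,6-dimethylocta-2,4-dienoate (CNP0160850.1) | C=C(COC(C)=O)[C@@]1(O)C[C@]2(C)C(=CC1=O)C=C[C@H](OC(=O)/C=C/C(C)=C/[C@H](C)CC)[C@H]2C | target

Total step count: 24.
Longest linear sequence: 19 steps (steps 1–10, 12–19 and 24).

Steps most likely to fail

Step 12. The enolate cross-coupling may stall at the hindered ring enolate, or it may overrun through isomerisation of the product into conjugation and a second alkenylation. The fallback sets out from 16 and builds the C7–C11 bond by carbonyl chemistry instead. A directed aldol addition of the lithium enolate of 16 (LiN(i-Pr)2, THF, −78 °C) to 1-[(triethylsilyl)oxy]propan-2-one should give the β-hydroxy ketone F1. Dehydration with the Burgess reagent (benzene, 50 °C) should then give the C7(11)-alkylidene enone F2, possibly together with 19. Deprotonation of F2 at its C12 methyl group with KN(SiMe3)2 leads to the same dienolate as 19, so the oxidation and methanolysis of step 13 bring the material back to the route at 21.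

Step 13. The oxidation of the dienolate may show poor facial selectivity at C7 and give a mixture of ketol epimers. The fallback sets out from 19 and replaces substrate control by catalyst control. The potassium dienolate is trapped with Me3SiCl as the trimethylsilyl dienol ether F3. F3 is oxidised in a Rubottom-type sequence by Shi epoxidation (KHSO5, K2CO3, MeCN–dimethoxymethane–H2O, 0 °C) with 1,2:4,5-di-O-isopropylidene-D-erythro-2,3-hexodiulo-2,6-pyranose or its enantiomer, whichever is matched to the required face. Acidic methanolysis of the silyloxy epoxide and of the triethylsilyl ether returns the material to the route at 21.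

Step 19. The ring closure may proceed with poor facial selectivity at C3 if the chromium alkoxide closes pseudo-axially. The fallback sets out from the C3-epimeric alcohol F4 formed in that case. A Mitsunobu esterification of F4 with acid 33 (PPh3, diisopropyl azodicarboxylate, toluene, 0 °C) inverts C3 and should give the target directly, so it rejoins the route at 35.

Further compounds
F1 | step 12 | (4S)-4-[(2S)-1-(tert-butyldiphenylsilyloxy)propan-2-yl]-6-[2-hydroxy-1-(triethylsilyloxy)propan-2-yl]-4-methyl-3-[(trimethylsilyl)ethynyl]cyclohex-2-en-1-one (diastereomer mixture) | CC(C)(C)[Si](OC[C@@H](C)[C@]1(C)CC(C(C)(O)CO[Si](CC)(CC)CC)C(=O)C=C1C#C[Si](C)(C)C)(c1ccccc1)c1ccccc1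
F2 | step 12 | (4S)-4-[(2S)-1-(tert-butyldiphenylsilyloxy)propan-2-yl]-4-methyl-6-[1-(triethylsilyloxy)propan-2-ylidene]-3-[(trimethylsilyl)ethynyl]cyclohex-2-en-1-one (E/Z mixture) | CC(C)(C)[Si](OC[C@@H](C)[C@]1(C)CC(=C(C)CO[Si](CC)(CC)CC)C(=O)C=C1C#C[Si](C)(C)C)(c1ccccc1)c1ccccc1
F3 | step 13 | tert-butyl{(2S)-2-[(1S)-1-methyl-5-[3-(triethylsilyloxy)prop-1-en-2-yl]-4-(trimethylsilyloxy)-2-[(trimethylsilyl)ethynyl]cyclohexa-2,4-dien-1-yl]propoxy}diphenylsilane | CC(C)(C)[Si](OC[C@@H](C)[C@]1(C)CC(C(=C)CO[Si](CC)(CC)CC)=C(O[Si](C)(C)C)C=C1C#C[Si](C)(C)C)(c1ccccc1)c1ccccc1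
F4 | step 19 | (3R,4S,5S,7S)-13-acetoxy-3,7-dihydroxyeremophila-1,9,11(12)-trien-8-one | C=C(COC(C)=O)[C@@]1(O)C[C@]2(C)C(=CC1=O)C=C[C@@H](O)[C@H]2C
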